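Q sits in the first phase and E in the second, and both earlier runs level off with J well short of the Q charged, although E went in at 2.5 equiv.

| flask | Q | E | remark | time | volume of the second phase over the first |
|---|---|---|---|---|---|
| dawn | 10 mM | 2.5 equiv | run made earlier |  |  |
| winter | 40 mM | 2.5 equiv | run made earlier |  |  |
| flask | 20 mM | 2.50 equiv |  | 30 h | 0.25 |

- dawn (time / h: J / %): 3.00: 14.6; 6.00: 28.9; 15.0: 45.2; 40.0: 51.6
- winter (time / h: J / %): 10.0: 69.7; 20.0: 76.7; 25.0: 77.0; 40.0: 77.6

(readings scatter by 1 percentage point)

- in the second phase: E; everything else is in the first
- charges count per volume of the first phase; a concentration in a rate is the amount of a species over the volume of its own phase; every rate counts per litre of the first phase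
- what was read earlier has a scatter of 1 percentage point, one standard deviation
- the earlier runs hold the two phases in the same ratio of volumes as the flask asked about

- amount of J at 30 h, in percent of the Q charged
- the change that raises the amount of J at 30 h, in percent of the Q charged most ("none" if none brings more than 2 percentage points) (Wednesday's / Saturday's / none)
- amount of J at 30 h, in percent of the Q charged, after Wednesday's

- Wednesday's: doubling the amount of E, all else as stated
- Saturday's: doubling the transfer coefficient of E, all else as stated

My own reckoning freezes one thing: Q falls in proportion to itself and to whatever reagent strength it meets (pseudo-first-order), so the log of Q charged over Q left measures what Q has felt. Counting as left whatever isn't J, the last readings give 0.726 for dawn and 1.50 for winter. This flask's E charge is twice dawn's and half winter's, so I take the middle on a ratio scale, 1.04: that is the exposure, the natural log of Q charged over Q left.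

Turn the settings one by one. Time: winter gains 0.9 percentage points between 20.0 h and 40.0 h, less than the scatter, so I read 30 h as plateau, and the exposure gives J at 64.7 %. Amount of E: Wednesday's matches winter's E charge, so I take the exposure as 1.50 and J as 78 %. Transfer: no run varies it; I expect it to move when the exposure arrives, and so less than 2 points.

The forecast reads the plateaus as balance, “the flask is therefore essentially at equilibrium”, and says 65 %, Wednesday's, and 81 % against my 78 %.

The flask gives 65.0 %. Wednesday's adds 18 points, reaching 82.8 %, above both figures, and Saturday's moves J by −1.3 points.

    Z → L (k = 0.00167 min⁻¹)
    Q + Z → J (k = 0.0908 L mol⁻¹ min⁻¹)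
    Z ⇌ E, rate k3*([Z] - [E]/K3) per volume of the first phase (partition coefficient = 1.06, kL = 0.00302 min⁻¹)
    2 Z → X (k = 0.0556 L mol⁻¹ min⁻¹)
    Q → D (k = 8.48 × 10⁻⁶ min⁻¹)

At 1.13 h, Q has a half-life of 6.2 h by its reaction with Z. Z passing into L alone has a half-life of 6.9 h, longer than that of Q. At 30.0 h, E stands at 0.411 % of its charge with 34.3 % of Q left, and at 300 h J stands at 66.1 %. The flask's J corresponds to an exposure of 1.05, beside the 1.04 reckoned. For the neighbour charged with 12 mM of Q, the same two readings give 55.0 %, and it stands at 54.1 %.

The earlier runs and the new flask were generated by integration for an exercise; scatter was added.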